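Rings A and B each carry, next to the phenol, a C7(OH)–C8H–C9H2OH arm; the arms have the same C7 configuration and differ only at C8. Both are therefore hydride-opened forms of one 3,4-diaryl oxetan-2-one, and the plan rests on disconnecting C7–C8 and O–C9 of that lactone. A cinchona alkaloid/LiClO4-catalysed ketene–aldehyde (2+2) cycloaddition closes the four-membered ring and sets C7 and C8 in one operation from a brominated, O-benzylated arylacetyl chloride and O-pivaloylvanillin. The cis adduct gives ring B's arm directly and, after C8 epimerisation, ring A's arm; the aryl bromides are later exchanged for the benzylic carbons of the trans-dibenzylbutyrolactone.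

Key step: step 7

Labels: ring A is the arene whose CH2 sits on lactone C4, ring B the one whose CH2 sits on lactone C3; in each arm C7 is the carbinol carbon, C8 the methine on ring A or B, C9 the CH2OH carbon.
Check of the target: lactone (3S,4S), trans; ring A arm (7S,8S); ring B arm (7S,8R); the cis adduct needed is (3S,4S). No structure needed correction.
Assumption: O-trimethylsilylquinidine is taken to give the (3S,4S) adduct; if the facial sense is the reverse, O-trimethylsilylquinine is used with nothing else changed.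
The enantiomer of the BINAP ruthenium catalyst is chosen to give the (S)-lactone in step 18.

Step 1
Reactants: 1 5-bromo-2-hydroxy-3-methoxybenzaldehyde
Product: 2 2-(benzyloxy)-5-bromo-3-methoxybenzaldehyde
Conditions: BnBr, K2CO3, DMF, 60 °C
Reagents that add atoms: benzyl bromide, BrCc1ccccc1
Why: Williamson O-alkylation of the phenoxide (SN2 on benzyl bromide), to which the aldehyde and the aryl bromide are inert.

Step 2
Reactants: 2 2-(benzyloxy)-5-bromo-3-methoxybenzaldehyde
Product: 3 2-(benzyloxy)-5-bromo-1-methoxy-3-(2-methoxyethenyl)benzene (E/Z mixture)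
Conditions: Ph3P(CH2OMe)Cl, KOtBu, THF, 0 °C to rt
Reagents that add atoms: (methoxymethyl)triphenylphosphonium chloride, COC[P+](c1ccccc1)(c1ccccc1)c1ccccc1.[Cl-]
Why: Wittig olefination by the non-stabilised methoxymethylene ylide gives the one-carbon-extended enol ether, and the alkene geometry is irrelevant because both isomers hydrolyse to the same aldehyde.

Step 3
Reactants: 3 2-(benzyloxy)-5-bromo-1-methoxy-3-(2-methoxyethenyl)benzene
Product: 4 [2-(benzyloxy)-5-bromo-3-methoxyphenyl]acetaldehyde
Conditions: 2 M aq. HCl, THF, 50 °C; used crude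
Reagents that add atoms: water, O
Why: Acid-catalysed enol ether hydrolysis (C-protonation, then hemiacetal collapse) should unmask the arylacetaldehyde, which is carried on at once because it enolises and air-oxidises easily.

Step 4
Reactants: 4 [2-(benzyloxy)-5-bromo-3-methoxyphenyl]acetaldehyde
Product: 5 [2-(benzyloxy)-5-bromo-3-methoxyphenyl]acetic acid
Conditions: NaClO2, NaH2PO4, 2-methyl-2-butene, t-BuOH/H2O, 0 °C to rt
Reagents that add atoms: sodium chlorite, [Na+].[O-]Cl=O
Why: Pinnick oxidation converts the aldehyde into the acid under buffered chlorite, the alkene scavenger trapping HOCl so that the electron-rich ring is not chlorinated.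

Step 5
Reactants: 5 [2-(benzyloxy)-5-bromo-3-methoxyphenyl]acetic acid
Product: 6 [2-(benzyloxy)-5-bromo-3-methoxyphenyl]acetyl chloride
Conditions: (COCl)2, DMF (cat.), CH2Cl2, 0 °C to rt; evaporated and used directly
Reagents that add atoms: oxalyl chloride, ClC(=O)C(Cl)=O
Why: DMF-catalysed (Vilsmeier-type) acyl chloride formation leaves only gaseous by-products, so the moisture-sensitive chloride can go straight into the cycloaddition.

Step 6
Reactants: 7 vanillin (4-hydroxy-3-methoxybenzaldehyde)
Product: 8 4-formyl-2-methoxyphenyl pivalate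
Conditions: PivCl, Et3N, DMAP (cat.), CH2Cl2, 0 °C to rt
Reagents that add atoms: pivaloyl chloride, CC(C)(C)C(Cl)=O
Why: DMAP-catalysed O-acylation of the phenol gives a hindered aryl ester that lowers the donor strength of the para oxygen for the steps that follow.

Step 7
Reactants: 6 [2-(benzyloxy)-5-bromo-3-methoxyphenyl]acetyl chloride; 8 4-formyl-2-methoxyphenyl pivalate
Product: 10 (3S,4S)-3-[2-(benzyloxy)-5-bromo-3-methoxyphenyl]-4-[3-methoxy-4-(pivaloyloxy)phenyl]oxetan-2-one (cis lactone), via arylketene 9 (not isolated)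
Conditions: O-trimethylsilylquinidine (15 mol %), LiClO4 (2 equiv), iPr2NEt (2.5 equiv), CH2Cl2/Et2O (2:1), −78 °C, 6 added over 4 h; cold work-up, short silica plug, used the same day
Reagents that add atoms: none
Why: iPr2NEt dehydrochlorinates 6 to arylketene 9, which the quinuclidine nitrogen of the alkaloid captures as an acylammonium enolate; this adds through a closed, lithium-bridged aldol transition state to the LiClO4-activated aldehyde 8 (C7–C8 bond), and the lithium aldolate then closes the oxetanone by 4-exo-trig attack on the acylammonium carbonyl (O–C9 bond) and releases the catalyst. The closest known reaction type is the cinchona alkaloid/lithium perchlorate co-catalysed acyl halide–aldehyde cyclocondensation that gives cis-3,4-disubstituted β-lactones. C7 is set by the alkaloid, which shields one enolate face and so presents a single aldehyde face, and C8 follows from the chair-like lithium-organised transition state, which places both aryl groups cis on the ring. The step needs cross-reaction over ketene dimerisation, cis over trans and one enantiomer: the aldehyde is non-enolisable and made more electrophilic by the 4-pivaloyloxy group, slow addition keeps free ketene low, and −78 °C keeps the acidic C8–H from epimerising under the amine. The acyloxy group also holds back ionisation of the benzylic C7–O bond and decarboxylation, so the lactone should survive a cold work-up and is carried on immediately.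

Step 8
Reactants: 10 cis lactone (3S,4S)
Product: 11 4-{(1S,2R)-2-[2-(benzyloxy)-5-bromo-3-methoxyphenyl]-1,3-dihydroxypropyl}-2-methoxyphenyl pivalate (ring B arm, 7S,8R)
Conditions: LiBH4 (1.0 equiv), THF, −20 to 0 °C
Reagents that add atoms: none
Why: Hydride attack on the strained acyl carbon opens the β-lactone by acyl C–O cleavage and reduces the resulting aldehyde (chemoselective ester reduction), so C7 and C8 are untouched and the hindered aryl pivalate should be spared at low temperature.

Step 9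
Reactants: 11 diol (1S,2R)
Product: 12 4-{(4S,5R)-5-[2-(benzyloxy)-5-bromo-3-methoxyphenyl]-2,2-dimethyl-1,3-dioxan-4-yl}-2-methoxyphenyl pivalate (cis-4,5-diaryl acetonide)
Conditions: Me2C(OMe)2, PPTS (cat.), CH2Cl2, rt
Reagents that add atoms: 2,2-dimethoxypropane, COC(C)(C)OC
Why: Acid-catalysed transketalisation closes the six-membered acetonide on the 1,3-diol, and the mild acid should not ionise the benzylic C7–O bond of the acyloxy-substituted ring.

Step 10
Reactants: 10 cis lactone (3S,4S), second portion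
Product: 13 (3R,4S)-3-[2-(benzyloxy)-5-bromo-3-methoxyphenyl]-4-[3-methoxy-4-(pivaloyloxy)phenyl]oxetan-2-one (trans lactone)
Conditions: DBU (0.2 equiv), CH2Cl2, 0 °C; filtered cold through silica, used directly
Reagents that add atoms: none
Why: Base-mediated epimerisation through the lactone enolate, since C8–H is benzylic and α to the acyl group and the equilibrium should favour the trans ring in which the two aryl groups no longer eclipse, while C7 has no acidic hydrogen and keeps its configuration.

Step 11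
Reactants: 13 trans lactone (3R,4S)
Product: 14 4-{(1S,2S)-2-[2-(benzyloxy)-5-bromo-3-methoxyphenyl]-1,3-dihydroxypropyl}-2-methoxyphenyl pivalate (ring A arm, 7S,8S)
Conditions: LiBH4 (1.0 equiv), THF, −20 to 0 °C
Reagents that add atoms: none
Why: The same reductive acyl C–O opening as in step 8 transfers the trans relationship of the lactone to the open diol without touching either stereocentre.

Step 12
Reactants: 14 diol (1S,2S)
Product: 15 4-{(4S,5S)-5-[2-(benzyloxy)-5-bromo-3-methoxyphenyl]-2,2-dimethyl-1,3-dioxan-4-yl}-2-methoxyphenyl pivalate (trans-4,5-diaryl acetonide)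
Conditions: Me2C(OMe)2, PPTS (cat.), CH2Cl2, rt
Reagents that add atoms: 2,2-dimethoxypropane, COC(C)(C)OC
Why: Acid-catalysed transketalisation as in step 9, here giving the dioxane with both aryl groups equatorial.

Step 13
Reactants: 12 acetonide (4S,5R)
Product: 16 4-{(4S,5R)-5-[2-(benzyloxy)-5-(hydroxymethyl)-3-methoxyphenyl]-2,2-dimethyl-1,3-dioxan-4-yl}-2-methoxyphenyl pivalate
Conditions: Bu3SnCH2OH, Pd(PPh3)4 (5 mol %), 1,4-dioxane, 95 °C
Reagents that add atoms: (tributylstannyl)methanol, OC[Sn](CCCC)(CCCC)CCCC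
Why: Stille coupling transfers the hydroxymethyl group from tin to the aryl bromide under neutral conditions that leave the pivalate, the benzyl ether and the acetonide alone.

Step 14
Reactants: 16 benzylic alcohol (4S,5R)
Product: 17 4-{(4S,5R)-5-[2-(benzyloxy)-5-(bromomethyl)-3-methoxyphenyl]-2,2-dimethyl-1,3-dioxan-4-yl}-2-methoxyphenyl pivalate
Conditions: CBr4, PPh3, 2,6-lutidine, CH2Cl2, 0 °C; used without storage
Reagents that add atoms: carbon tetrabromide, BrC(Br)(Br)Br
Why: Appel bromination (oxyphosphonium formation, then SN2 by bromide) of the primary benzylic alcohol, with lutidine buffering traces of HBr so that the acetonide stays on.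

Step 15
Reactants: 15 acetonide (4S,5S)
Product: 18 4-{(4S,5S)-5-[2-(benzyloxy)-5-(hydroxymethyl)-3-methoxyphenyl]-2,2-dimethyl-1,3-dioxan-4-yl}-2-methoxyphenyl pivalate
Conditions: Bu3SnCH2OH, Pd(PPh3)4 (5 mol %), 1,4-dioxane, 95 °C
Reagents that add atoms: (tributylstannyl)methanol, OC[Sn](CCCC)(CCCC)CCCC
Why: Stille hydroxymethylation as in step 13, the unhindered aryl bromide being the only site that undergoes oxidative addition.

Step 16
Reactants: 18 benzylic alcohol (4S,5S)
Product: 19 4-{(4S,5S)-5-[2-(benzyloxy)-5-(bromomethyl)-3-methoxyphenyl]-2,2-dimethyl-1,3-dioxan-4-yl}-2-methoxyphenyl pivalate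
Conditions: CBr4, PPh3, 2,6-lutidine, CH2Cl2, 0 °C; used without storage
Reagents that add atoms: carbon tetrabromide, BrC(Br)(Br)Br
Why: Appel bromination as in step 14.

Step 17
Reactants: 19 benzylic bromide (4S,5S); 20 4-bromofuran-2(5H)-one
Product: 22 4-{(4S,5S)-5-[2-(benzyloxy)-3-methoxy-5-[(5-oxo-2,5-dihydrofuran-3-yl)methyl]phenyl]-2,2-dimethyl-1,3-dioxan-4-yl}-2-methoxyphenyl pivalate (butenolide), via benzylzinc bromide 21 (not isolated)
Conditions: Zn dust, LiCl, THF, 0 °C to rt; then 20, Pd(PPh3)4 (3 mol %), THF, rt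
Reagents that add atoms: none
Why: LiCl-assisted zinc insertion into the benzylic C–Br bond gives an ester-tolerant benzylzinc reagent, and Negishi coupling with the β-bromo enoate 20 (oxidative addition to zerovalent palladium, transmetalation, reductive elimination) forms the benzyl–C4 bond.

Step 18
Reactants: 22 butenolide
Product: 23 4-{(4S,5S)-5-[2-(benzyloxy)-3-methoxy-5-{[(3S)-5-oxooxolan-3-yl]methyl}phenyl]-2,2-dimethyl-1,3-dioxan-4-yl}-2-methoxyphenyl pivalate
Conditions: H2 (50 atm), Ru(OAc)2(BINAP) (2 mol %, used as whichever enantiomer delivers 23), MeOH/CH2Cl2 (4:1), 50 °C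
Reagents that add atoms: none
Why: Enantioselective hydrogenation of a β-substituted butenolide by a BINAP–ruthenium dicarboxylate, in which the lactone carbonyl binds the metal and the ligand selects the alkene face, sets lactone C4 as S independently of the remote arm, and the homogeneous catalyst does not cleave benzyl ethers.

Step 19
Reactants: 23 (S)-lactone carrying the ring A fragment; 17 benzylic bromide (4S,5R)
Product: 25 fully protected (3S,4S)-trans-dibenzylbutyrolactone (C3 benzyl from 17; C4 benzyl from 23; two acetonides; two benzyl ethers; two pivalates), via lithium enolate 24 (not isolated)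
Conditions: LiN(SiMe3)2, THF, −78 °C; then 17, DMPU, −78 to −40 °C
Reagents that add atoms: none
Why: Lithium enolate alkylation of a 4-substituted butyrolactone, in which the benzylic bromide approaches anti to the C4 substituent and so gives the 3,4-trans lactone with C3 as S, while at −78 °C the hindered aryl pivalates should not be attacked.

Step 20
Reactants: 25 fully protected lactone
Product: 26 (3S,4S)-lactone with both 1,3-diols free (tetraol; two benzyl ethers and two pivalates retained)
Conditions: AcOH/THF/H2O (3:1:1), 40 °C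
Reagents that add atoms: none
Why: Acid-catalysed acetal hydrolysis via the tertiary oxocarbenium ion removes both dioxanes while the guaiacyl oxygens are still acylated and the ring A and ring B phenols still benzylated, so the benzylic C7–O bonds neither ionise nor find an internal phenol to cyclise onto.

Step 21
Reactants: 26 tetraol bis-pivalate
Product: 27 (3S,4S)-lactone with free diols and free guaiacyl phenols (ring A and ring B phenols still benzylated)
Conditions: K2CO3, MeOH, 0 °C to rt, argon; NH4Cl work-up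
Reagents that add atoms: none
Why: Base-mediated transesterification cleaves the aryl pivalates because phenoxide is a good leaving group, and any methanolysis of the γ-lactone reverses on neutralisation with the already thermodynamic trans configuration retained.

Step 22
Reactants: 27 bis(benzyl ether)
Product: 28 CNP0113972.1, (3S,4S)-3-{4-hydroxy-3-[(1S,2R)-1,3-dihydroxy-1-(4-hydroxy-3-methoxyphenyl)propan-2-yl]-5-methoxybenzyl}-4-{4-hydroxy-3-[(1S,2S)-1,3-dihydroxy-1-(4-hydroxy-3-methoxyphenyl)propan-2-yl]-5-methoxybenzyl}oxolan-2-one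
Conditions: H2 (1 atm), 10% Pd/C, EtOAc/MeOH, rt, stopped at full conversion
Reagents that add atoms: none
Why: Hydrogenolysis of the two aryl benzyl ethers on palladium under neutral conditions is much faster than cleavage of the secondary benzylic alcohols, so the last step needs neither acid nor base.

Compound list
1 | 5-bromo-2-hydroxy-3-methoxybenzaldehyde | COc1cc(Br)cc(C=O)c1O | starting material
2 | 2-(benzyloxy)-5-bromo-3-methoxybenzaldehyde | COc1cc(Br)cc(C=O)c1OCc1ccccc1 | intermediate
3 | 2-(benzyloxy)-5-bromo-1-methoxy-3-(2-methoxyethenyl)benzene (E/Z mixture) | COC=Cc1cc(Br)cc(OC)c1OCc1ccccc1 | intermediate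
4 | [2-(benzyloxy)-5-bromo-3-methoxyphenyl]acetaldehyde | O=CCc1cc(Br)cc(OC)c1OCc1ccccc1 | intermediate
5 | [2-(benzyloxy)-5-bromo-3-methoxyphenyl]acetic acid | OC(=O)Cc1cc(Br)cc(OC)c1OCc1ccccc1 | intermediate
6 | [2-(benzyloxy)-5-bromo-3-methoxyphenyl]acetyl chloride | ClC(=O)Cc1cc(Br)cc(OC)c1OCc1ccccc1 | intermediate
7 | vanillin | COc1cc(C=O)ccc1O | starting material
8 | 4-formyl-2-methoxyphenyl pivalate | COc1cc(C=O)ccc1OC(=O)C(C)(C)C | intermediate
9 | [2-(benzyloxy)-5-bromo-3-methoxyphenyl]ketene | O=C=Cc1cc(Br)cc(OC)c1OCc1ccccc1 | intermediate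
10 | (3S,4S)-3-[2-(benzyloxy)-5-bromo-3-methoxyphenyl]-4-[3-methoxy-4-(pivaloyloxy)phenyl]oxetan-2-one (cis) | COc1cc(Br)cc([C@@H]2C(=O)O[C@@H]2c3ccc(OC(=O)C(C)(C)C)c(OC)c3)c1OCc4ccccc4 | intermediate
11 | 4-{(1S,2R)-2-[2-(benzyloxy)-5-bromo-3-methoxyphenyl]-1,3-dihydroxypropyl}-2-methoxyphenyl pivalate | COc1cc(Br)cc([C@H](CO)[C@H](O)c2ccc(OC(=O)C(C)(C)C)c(OC)c2)c1OCc3ccccc3 | intermediate
12 | 4-{(4S,5R)-5-[2-(benzyloxy)-5-bromo-3-methoxyphenyl]-2,2-dimethyl-1,3-dioxan-4-yl}-2-methoxyphenyl pivalate | COc1cc(Br)cc([C@@H]2COC(C)(C)O[C@@H]2c3ccc(OC(=O)C(C)(C)C)c(OC)c3)c1OCc4ccccc4 | intermediate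
13 | (3R,4S)-3-[2-(benzyloxy)-5-bromo-3-methoxyphenyl]-4-[3-methoxy-4-(pivaloyloxy)phenyl]oxetan-2-one (trans) | COc1cc(Br)cc([C@H]2C(=O)O[C@@H]2c3ccc(OC(=O)C(C)(C)C)c(OC)c3)c1OCc4ccccc4 | intermediate
14 | 4-{(1S,2S)-2-[2-(benzyloxy)-5-bromo-3-methoxyphenyl]-1,3-dihydroxypropyl}-2-methoxyphenyl pivalate | COc1cc(Br)cc([C@@H](CO)[C@H](O)c2ccc(OC(=O)C(C)(C)C)c(OC)c2)c1OCc3ccccc3 | intermediate
15 | 4-{(4S,5S)-5-[2-(benzyloxy)-5-bromo-3-methoxyphenyl]-2,2-dimethyl-1,3-dioxan-4-yl}-2-methoxyphenyl pivalate | COc1cc(Br)cc([C@H]2COC(C)(C)O[C@@H]2c3ccc(OC(=O)C(C)(C)C)c(OC)c3)c1OCc4ccccc4 | intermediate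
16 | 4-{(4S,5R)-5-[2-(benzyloxy)-5-(hydroxymethyl)-3-methoxyphenyl]-2,2-dimethyl-1,3-dioxan-4-yl}-2-methoxyphenyl pivalate | COc1cc(CO)cc([C@@H]2COC(C)(C)O[C@@H]2c3ccc(OC(=O)C(C)(C)C)c(OC)c3)c1OCc4ccccc4 | intermediate
17 | 4-{(4S,5R)-5-[2-(benzyloxy)-5-(bromomethyl)-3-methoxyphenyl]-2,2-dimethyl-1,3-dioxan-4-yl}-2-methoxyphenyl pivalate | COc1cc(CBr)cc([C@@H]2COC(C)(C)O[C@@H]2c3ccc(OC(=O)C(C)(C)C)c(OC)c3)c1OCc4ccccc4 | intermediate
18 | 4-{(4S,5S)-5-[2-(benzyloxy)-5-(hydroxymethyl)-3-methoxyphenyl]-2,2-dimethyl-1,3-dioxan-4-yl}-2-methoxyphenyl pivalate | COc1cc(CO)cc([C@H]2COC(C)(C)O[C@@H]2c3ccc(OC(=O)C(C)(C)C)c(OC)c3)c1OCc4ccccc4 | intermediate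
19 | 4-{(4S,5S)-5-[2-(benzyloxy)-5-(bromomethyl)-3-methoxyphenyl]-2,2-dimethyl-1,3-dioxan-4-yl}-2-methoxyphenyl pivalate | COc1cc(CBr)cc([C@H]2COC(C)(C)O[C@@H]2c3ccc(OC(=O)C(C)(C)C)c(OC)c3)c1OCc4ccccc4 | intermediate
20 | 4-bromofuran-2(5H)-one | BrC1=CC(=O)OC1 | starting material
21 | benzylzinc bromide formed from 19 | COc1cc(C[Zn]Br)cc([C@H]2COC(C)(C)O[C@@H]2c3ccc(OC(=O)C(C)(C)C)c(OC)c3)c1OCc4ccccc4 | intermediate
22 | 4-{(4S,5S)-5-[2-(benzyloxy)-3-methoxy-5-[(5-oxo-2,5-dihydrofuran-3-yl)methyl]phenyl]-2,2-dimethyl-1,3-dioxan-4-yl}-2-methoxyphenyl pivalate | COc1cc(CC2=CC(=O)OC2)cc([C@H]3COC(C)(C)O[C@@H]3c4ccc(OC(=O)C(C)(C)C)c(OC)c4)c1OCc5ccccc5 | intermediate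
23 | 4-{(4S,5S)-5-[2-(benzyloxy)-3-methoxy-5-{[(3S)-5-oxooxolan-3-yl]methyl}phenyl]-2,2-dimethyl-1,3-dioxan-4-yl}-2-methoxyphenyl pivalate | COc1cc(C[C@H]2CC(=O)OC2)cc([C@H]3COC(C)(C)O[C@@H]3c4ccc(OC(=O)C(C)(C)C)c(OC)c4)c1OCc5ccccc5 | intermediate
24 | lithium enolate of 23 | COc1cc(C[C@H]2C=C(O[Li])OC2)cc([C@H]3COC(C)(C)O[C@@H]3c4ccc(OC(=O)C(C)(C)C)c(OC)c4)c1OCc5ccccc5 | intermediate
25 | (3S,4S)-oxolan-2-one with, on C3, the 4-(benzyloxy)-3-methoxy-5-[(4S,5R)-2,2-dimethyl-4-(3-methoxy-4-pivaloyloxyphenyl)-1,3-dioxan-5-yl]benzyl group and, on C4, the corresponding (4S,5S) group | COc1cc(C[C@@H]2COC(=O)[C@H]2Cc3cc(OC)c(OCc4ccccc4)c([C@@H]5COC(C)(C)O[C@@H]5c6ccc(OC(=O)C(C)(C)C)c(OC)c6)c3)cc([C@H]7COC(C)(C)O[C@@H]7c8ccc(OC(=O)C(C)(C)C)c(OC)c8)c1OCc9ccccc9 | intermediate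
26 | tetraol from 25: both acetonides removed, ring B arm (1S,2R), ring A arm (1S,2S), two benzyl ethers and two pivalates retained | COc1cc(C[C@@H]2COC(=O)[C@H]2Cc3cc(OC)c(OCc4ccccc4)c([C@H](CO)[C@H](O)c5ccc(OC(=O)C(C)(C)C)c(OC)c5)c3)cc([C@@H](CO)[C@H](O)c6ccc(OC(=O)C(C)(C)C)c(OC)c6)c1OCc7ccccc7 | intermediate
27 | 26 with both pivalates removed (guaiacyl phenols free, ring A and ring B phenols benzylated) | COc1cc(C[C@@H]2COC(=O)[C@H]2Cc3cc(OC)c(OCc4ccccc4)c([C@H](CO)[C@H](O)c5ccc(O)c(OC)c5)c3)cc([C@@H](CO)[C@H](O)c6ccc(O)c(OC)c6)c1OCc7ccccc7 | intermediate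
28 | CNP0113972.1 | COc1cc(C[C@@H]2COC(=O)[C@H]2Cc3cc(OC)c(O)c([C@H](CO)[C@H](O)c4ccc(O)c(OC)c4)c3)cc([C@@H](CO)[C@H](O)c5ccc(O)c(OC)c5)c1O | target

Total step count: 22.
Longest linear sequence: 17 steps from 1 (steps 1, 2, 3, 4, 5, 7, 10, 11, 12, 15, 16, 17, 18, 19, 20, 21, 22).

Steps most likely to fail

Step 7. Dimerisation of the aryl-substituted ketene may outrun the cross-cycloaddition, facial or cis selectivity may be insufficient for an arylketene, or the 4-aryl lactone may ionise and decarboxylate on work-up. The fallback replaces the catalytic cycloaddition by an auxiliary-controlled aldol and bypasses the lactone. It sets out from acid 5 (with aldehyde 8) and comes back at diol 11. Acid 5 is activated as its mixed pivalic anhydride (PivCl, Et3N, THF) and acylates lithiated (S)-4-benzyloxazolidin-2-one to give the N-arylacetyl oxazolidinone F1. Its dibutylboron Z-enolate (Bu2BOTf, iPr2NEt, CH2Cl2, −78 °C) adds to 8 through a Zimmerman–Traxler chair (Evans aldol) to give the syn aldol adduct F2, which has the (7S,8S) arm configuration. LiBH4 in wet THF at 0 °C removes the auxiliary reductively and gives 11. Because 10 is then not available, the ring A arm is taken from the same imide by the anti-aldol described under step 10.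

Step 10. Nucleophilic opening of the lactone by the amidine, decarboxylation, or incomplete equilibration to a cis/trans mixture may occur. The fallback sets C8 by an anti-selective aldol instead of epimerising. It sets out from acid 5 (through the N-arylacetyl oxazolidinone F1, made as above) with aldehyde 8 and comes back at diol 14. The magnesium-catalysed direct aldol of the N-acyloxazolidinone with the aromatic aldehyde (MgCl2 10 mol %, Et3N, Me3SiCl, EtOAc, rt) should give the O-trimethylsilyl anti adduct F3. On the chelated-enolate model, C8 is then opposite to that of the boron aldol while C7 is the same, that is (7S,8R); if the opposite anti adduct formed, the (R)-auxiliary would be used. Brief treatment with CF3CO2H in MeOH gives the anti aldol adduct F4, and LiBH4 in wet THF at 0 °C gives 14.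

Step 18. Facial selectivity on the trisubstituted butenolide may be poor, or the alkene may migrate out of conjugation before it is reduced. The fallback sets lactone C4 by auxiliary-controlled alkylation and replaces steps 17 and 18. It sets out from bromide 19 and comes back at lactone 23. Mono-tert-butyl succinate is coupled with (S)-4-benzyloxazolidin-2-one (PivCl, Et3N, LiCl, THF) to give the succinate imide F5. Its sodium enolate (NaN(SiMe3)2, THF, −78 °C) is alkylated by 19 on the face away from the auxiliary benzyl group to give the alkylated imide F6, with the new centre S. LiBH4 in wet THF at 0 °C reduces only the imide carbonyl to give the hydroxy ester F7, and TsOH (cat.) in CH2Cl2 closes the lactone to 23.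

Further compounds
F1 | step 7 | (4S)-4-benzyl-3-{[2-(benzyloxy)-5-bromo-3-methoxyphenyl]acetyl}oxazolidin-2-one | COc1cc(Br)cc(CC(=O)N2[C@@H](Cc3ccccc3)COC2=O)c1OCc4ccccc4
F2 | step 7 | 4-{(1S,2S)-3-[(4S)-4-benzyl-2-oxooxazolidin-3-yl]-2-[2-(benzyloxy)-5-bromo-3-methoxyphenyl]-1-hydroxy-3-oxopropyl}-2-methoxyphenyl pivalate (syn adduct) | COc1cc(Br)cc([C@H](C(=O)N2[C@@H](Cc3ccccc3)COC2=O)[C@H](O)c4ccc(OC(=O)C(C)(C)C)c(OC)c4)c1OCc5ccccc5
F3 | step 10 | 4-{(1S,2R)-3-[(4S)-4-benzyl-2-oxooxazolidin-3-yl]-2-[2-(benzyloxy)-5-bromo-3-methoxyphenyl]-3-oxo-1-(trimethylsilyloxy)propyl}-2-methoxyphenyl pivalate (anti adduct, silyl ether) | COc1cc(Br)cc([C@@H](C(=O)N2[C@@H](Cc3ccccc3)COC2=O)[C@H](O[Si](C)(C)C)c4ccc(OC(=O)C(C)(C)C)c(OC)c4)c1OCc5ccccc5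
F4 | step 10 | 4-{(1S,2R)-3-[(4S)-4-benzyl-2-oxooxazolidin-3-yl]-2-[2-(benzyloxy)-5-bromo-3-methoxyphenyl]-1-hydroxy-3-oxopropyl}-2-methoxyphenyl pivalate (anti adduct) | COc1cc(Br)cc([C@@H](C(=O)N2[C@@H](Cc3ccccc3)COC2=O)[C@H](O)c4ccc(OC(=O)C(C)(C)C)c(OC)c4)c1OCc5ccccc5
F5 | step 18 | tert-butyl 4-[(4S)-4-benzyl-2-oxooxazolidin-3-yl]-4-oxobutanoate | CC(C)(C)OC(=O)CCC(=O)N1[C@@H](Cc2ccccc2)COC1=O
F6 | step 18 | tert-butyl (3S)-4-[(4S)-4-benzyl-2-oxooxazolidin-3-yl]-3-{4-(benzyloxy)-3-methoxy-5-[(4S,5S)-2,2-dimethyl-4-(3-methoxy-4-pivaloyloxyphenyl)-1,3-dioxan-5-yl]benzyl}-4-oxobutanoate | COc1cc(C[C@@H](CC(=O)OC(C)(C)C)C(=O)N2[C@@H](Cc3ccccc3)COC2=O)cc([C@H]4COC(C)(C)O[C@@H]4c5ccc(OC(=O)C(C)(C)C)c(OC)c5)c1OCc6ccccc6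
F7 | step 18 | tert-butyl (3S)-3-{4-(benzyloxy)-3-methoxy-5-[(4S,5S)-2,2-dimethyl-4-(3-methoxy-4-pivaloyloxyphenyl)-1,3-dioxan-5-yl]benzyl}-4-hydroxybutanoate | COc1cc(C[C@@H](CC(=O)OC(C)(C)C)CO)cc([C@H]4COC(C)(C)O[C@@H]4c5ccc(OC(=O)C(C)(C)C)c(OC)c5)c1OCc6ccccc6
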